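Ring C is a phloroglucinol unit (ring oxygens on C1, C3 and C5) with a fourth oxygen on C4, so its six carbons map onto a 3,5-dioxohexanoate chain whose 3-oxygen is already the ring B aryl ether and whose carbon 6 bears the ring D aryloxy group. The route rests on one intramolecular Claisen condensation of chain carbon 6 onto the ester carbon: it forms the ring C C3–C4 bond, aromatises ring C and leaves only its two hydroxyls free. The precursor is methyl (E)-3-aryloxy-6-aryloxy-5-oxohex-2-enoate 22, joined from a ring A–B phenol and a ring D–E aryloxyacetamide, both made by ortho-bromobenzaldehyde etherification and Baeyer–Villiger oxidation.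

Key step: step 14

Remarks: Bn = benzyl. The target has no stereocentre; the only stereochemical element in the route is the (E) enol ether of 21 and 22 (ester cis to the carbon chain), which vanishes on aromatisation. Compounds 1, 9, 11, 15 and 20 are taken as purchased. In 22 the ester stays a methyl ester and every hydroxyl outside ring C is a benzyl ether, so the closure liberates only methoxide and one hydrogenolysis finishes the synthesis.

**Route**

Step 1
Reactants: 1 3,4,5-trihydroxybenzaldehyde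
Product: 2 3,4,5-tris(benzyloxy)benzaldehyde
Conditions: BnBr (3.6 equiv), K2CO3, DMF, 60 °C, N2
Reagents that add atoms: benzyl bromide, BrCc1ccccc1
Why: Williamson ether synthesis in which the three phenoxides are benzylated under nitrogen while the aldehyde is inert to K2CO3.

Step 2
Reactants: 2 3,4,5-tris(benzyloxy)benzaldehyde
Product: 4 3,4,5-tris(benzyloxy)phenol, via aryl formate 3 (not isolated)
Conditions: mCPBA, CH2Cl2, 0 °C → rt; aq. NaHCO3/Na2S2O3 wash; then K2CO3 (0.2 equiv), MeOH, rt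
Reagents that add atoms: 3-chloroperoxybenzoic acid (mCPBA), OOC(=O)c1cccc(Cl)c1
Why: Baeyer–Villiger oxidation in which the aryl group, made electron-rich by the para benzyloxy substituent, migrates in preference to hydrogen to give the formate, which catalytic carbonate in methanol transesterifies to the phenol.

Step 3
Reactants: 2 3,4,5-tris(benzyloxy)benzaldehyde
Product: 5 2-bromo-3,4,5-tris(benzyloxy)benzaldehyde
Conditions: NBS (1.05 equiv), MeCN, rt → 40 °C, dark
Reagents that add atoms: N-bromosuccinimide, O=C1CCC(=O)N1Br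
Why: Electrophilic aromatic bromination at one of the two equivalent free positions (ortho to the formyl group, ortho and para to benzyloxy groups), run in a polar solvent in the dark so that the benzylic C–H bonds are not attacked.

Step 4
Reactants: 4 3,4,5-tris(benzyloxy)phenol and 5 2-bromo-3,4,5-tris(benzyloxy)benzaldehyde
Product: 6 3,4,5-tris(benzyloxy)-2-[3,4,5-tris(benzyloxy)phenoxy]benzaldehyde
Conditions: CuI (20 mol%), picolinic acid (40 mol%), K3PO4 (2 equiv), DMSO, 90 °C, argon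
Reagents that add atoms: none
Why: Ullmann-type C–O coupling in which the ortho formyl group activates the C–Br bond and the picolinate ligand allows substitution at a bromide flanked on both sides, the unhindered phenoxide of 4 being a good partner.

Step 5
Reactants: 6 3,4,5-tris(benzyloxy)-2-[3,4,5-tris(benzyloxy)phenoxy]benzaldehyde
Product: 8 3,4,5-tris(benzyloxy)-2-[3,4,5-tris(benzyloxy)phenoxy]phenol, via aryl formate 7 (not isolated)
Conditions: mCPBA (1.3 equiv), CH2Cl2, 0 °C → rt; aq. NaHCO3/Na2S2O3 wash; then K2CO3 (0.2 equiv), MeOH, rt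
Reagents that add atoms: 3-chloroperoxybenzoic acid (mCPBA), OOC(=O)c1cccc(Cl)c1
Why: Baeyer–Villiger oxidation of an aldehyde whose ring carries an ortho aryloxy and a para benzyloxy group, so aryl migration should dominate, followed by methanolysis of the formate to the ring D phenol.

Step 6
Reactants: 8 3,4,5-tris(benzyloxy)-2-[3,4,5-tris(benzyloxy)phenoxy]phenol and 9 2-chloro-N-methoxy-N-methylacetamide
Product: 10 N-methoxy-N-methyl-2-{3,4,5-tris(benzyloxy)-2-[3,4,5-tris(benzyloxy)phenoxy]phenoxy}acetamide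
Conditions: K2CO3 (2 equiv), NaI (0.1 equiv), DMF, 60 °C
Reagents that add atoms: none
Why: Williamson ether synthesis (SN2 of the phenoxide on the α-chloro amide, assisted by iodide exchange), which installs chain carbons 5 and 6 as a Weinreb amide.

Step 7
Reactants: 11 2,4,6-trihydroxybenzaldehyde
Product: 12 2,4,6-tris(benzyloxy)benzaldehyde
Conditions: BnBr (3.6 equiv), K2CO3, DMF, 70 °C, N2
Reagents that add atoms: benzyl bromide, BrCc1ccccc1
Why: Williamson ether synthesis in which heating overcomes the hydrogen bonding of the two ortho hydroxyls and the formyl group damps C-benzylation of the phloroglucinol ring.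

Step 8
Reactants: 12 2,4,6-tris(benzyloxy)benzaldehyde
Product: 14 2,4,6-tris(benzyloxy)phenol, via aryl formate 13 (not isolated)
Conditions: mCPBA (1.2 equiv), CH2Cl2, 0 °C; aq. NaHCO3/Na2S2O3 wash; then K2CO3 (0.2 equiv), MeOH, rt, argon
Reagents that add atoms: 3-chloroperoxybenzoic acid (mCPBA), OOC(=O)c1cccc(Cl)c1
Why: Baeyer–Villiger oxidation of a 2,4,6-trialkoxybenzaldehyde, for which aryl migration is strongly favoured, followed by methanolysis of the formate.

Step 9
Reactants: 15 1,3-bis(benzyloxy)-5-bromobenzene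
Product: 16 2-bromo-4,6-bis(benzyloxy)benzaldehyde
Conditions: POCl3 (1.5 equiv), DMF, 0 → 75 °C; then H2O
Reagents that add atoms: N,N-dimethylformamide, CN(C)C=O; water, O
Why: Vilsmeier–Haack formylation, expected next to bromine (para to one benzyloxy group and ortho to the other) because the site between the two benzyloxy groups is more hindered, as is known for 1-bromo-3,5-dialkoxybenzenes, with any minor regioisomer removed by crystallisation.

Step 10
Reactants: 14 2,4,6-tris(benzyloxy)phenol and 16 2-bromo-4,6-bis(benzyloxy)benzaldehyde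
Product: 17 4,6-bis(benzyloxy)-2-[2,4,6-tris(benzyloxy)phenoxy]benzaldehyde
Conditions: CuI (20 mol%), picolinic acid (40 mol%), K3PO4 (2 equiv), DMSO, 100 °C, argon
Reagents that add atoms: none
Why: Ullmann-type C–O coupling of a 2,6-disubstituted phenol, a case the CuI/picolinic acid system handles, with a bromide that has only one ortho substituent and is activated by that formyl group.

Step 11
Reactants: 17 4,6-bis(benzyloxy)-2-[2,4,6-tris(benzyloxy)phenoxy]benzaldehyde
Product: 19 2,4-bis(benzyloxy)-6-[2,4,6-tris(benzyloxy)phenoxy]phenol, via aryl formate 18 (not isolated)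
Conditions: mCPBA (1.2 equiv), CH2Cl2, 0 °C; aq. NaHCO3/Na2S2O3 wash; then K2CO3 (0.2 equiv), MeOH, rt, argon
Reagents that add atoms: 3-chloroperoxybenzoic acid (mCPBA), OOC(=O)c1cccc(Cl)c1
Why: Baeyer–Villiger oxidation of a 2,4,6-trioxygenated benzaldehyde followed by formate methanolysis, which turns the former formyl carbon of ring B into the phenol that will become the ring B–ring C ether oxygen.

Step 12
Reactants: 19 2,4-bis(benzyloxy)-6-[2,4,6-tris(benzyloxy)phenoxy]phenol and 20 methyl but-2-ynoate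
Product: 21 methyl (E)-3-{2,4-bis(benzyloxy)-6-[2,4,6-tris(benzyloxy)phenoxy]phenoxy}but-2-enoate
Conditions: 20 (1.5 equiv), Cs2CO3 (0.3 equiv), DMF, 60 °C, argon
Reagents that add atoms: none
Why: Oxa-Michael addition of the phenoxide to the alkynoate under reversible, base-equilibrating conditions, which should deliver the thermodynamically preferred (E) isomer with the bulky aryloxy group trans to the ester and the methyl group cis to it.

Step 13
Reactants: 21 methyl (E)-3-{2,4-bis(benzyloxy)-6-[2,4,6-tris(benzyloxy)phenoxy]phenoxy}but-2-enoate and 10 N-methoxy-N-methyl-2-{3,4,5-tris(benzyloxy)-2-[3,4,5-tris(benzyloxy)phenoxy]phenoxy}acetamide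
Product: 22 methyl (E)-3-{2,4-bis(benzyloxy)-6-[2,4,6-tris(benzyloxy)phenoxy]phenoxy}-5-oxo-6-{3,4,5-tris(benzyloxy)-2-[3,4,5-tris(benzyloxy)phenoxy]phenoxy}hex-2-enoate
Conditions: LiN(i-Pr)2 (1.1 equiv), THF, −78 °C; then 10 (1.1 equiv), −78 → −50 °C; AcOH, −78 °C
Reagents that add atoms: none
Why: γ-Acylation of the extended lithium enolate of a 3-oxycrotonate (vinylogous Claisen-type acylation), in which the methyl group cis to the ester is deprotonated, its carbon attacks the Weinreb amide, and the chelated tetrahedral adduct keeps the ketone masked until the cold acidic quench, so over-addition and lactonisation are avoided and the (E) geometry is kept.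

Step 14
Reactants: 22 methyl (E)-3-{2,4-bis(benzyloxy)-6-[2,4,6-tris(benzyloxy)phenoxy]phenoxy}-5-oxo-6-{3,4,5-tris(benzyloxy)-2-[3,4,5-tris(benzyloxy)phenoxy]phenoxy}hex-2-enoate
Product: 23 5-{2,4-bis(benzyloxy)-6-[2,4,6-tris(benzyloxy)phenoxy]phenoxy}-2-{3,4,5-tris(benzyloxy)-2-[3,4,5-tris(benzyloxy)phenoxy]phenoxy}benzene-1,3-diol
Conditions: KOt-Bu (3 equiv), THF/t-BuOH (10:1), 0 → 40 °C, argon; then AcOH
Reagents that add atoms: none
Why: This is an intramolecular Claisen (Dieckmann-type) condensation of a δ-keto ester, the closure that gives cyclohexane-1,3-diones and turns 3,5-dioxohexanoates into phloroglucinols: the alkoxide first removes the most acidic hydrogen on chain carbon 4 to give a delocalised anion in which the ester is switched off, and proton shuttling through tert-butanol supplies small amounts of the carbon 6 enolate (acidified by the ketone and the ring D aryloxy group) with the enoate still neutral. That enolate carbon adds to the ester carbonyl in a 6-(enolendo)-exo-trig closure, forming the ring C C3–C4 bond; loss of methoxide and two tautomerisations give the aromatic 1,3-diol, whose irreversible formation as the dipotassium diphenoxide should pull all equilibria forward. No stereocentre is formed. The step needs C- over O-acylation by the ketone enolate and retention of the ring B aryloxy group: the (E) enol ether holds the ester cis to the chain (and re-equilibrates through the carbon 4 anion if it scrambles), the hindered alkoxide does not add to chain carbon 3, and the substrate rests as an anion that shields that carbon from the liberated methoxide. Any 4-aryloxy-2-pyranone formed by O-closure can be reopened at its lactone carbonyl by that methoxide and returned to the same manifold.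

Step 15
Reactants: 23 5-{2,4-bis(benzyloxy)-6-[2,4,6-tris(benzyloxy)phenoxy]phenoxy}-2-{3,4,5-tris(benzyloxy)-2-[3,4,5-tris(benzyloxy)phenoxy]phenoxy}benzene-1,3-diol
Product: 24 5-[2,4-dihydroxy-6-(2,4,6-trihydroxyphenoxy)phenoxy]-2-[3,4,5-trihydroxy-2-(3,4,5-trihydroxyphenoxy)phenoxy]benzene-1,3-diol (target)
Conditions: H2 (1 atm), 10% Pd/C, THF/MeOH (1:1), rt; filtration under argon
Reagents that add atoms: none
Why: Catalytic hydrogenolysis of the eleven benzyl ethers, which leaves the diaryl ether bonds and the arene rings untouched and exposes the air-sensitive polyphenol only in the last, neutral operation.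

**Compound list**

1 | 3,4,5-trihydroxybenzaldehyde | O=Cc1cc(O)c(O)c(O)c1 | starting material
2 | 3,4,5-tris(benzyloxy)benzaldehyde | O=Cc1cc(OCc9ccccc9)c(OCc9ccccc9)c(OCc9ccccc9)c1 | intermediate
3 | 3,4,5-tris(benzyloxy)phenyl formate | O=COc1cc(OCc9ccccc9)c(OCc9ccccc9)c(OCc9ccccc9)c1 | intermediate
4 | 3,4,5-tris(benzyloxy)phenol | Oc1cc(OCc9ccccc9)c(OCc9ccccc9)c(OCc9ccccc9)c1 | intermediate
5 | 2-bromo-3,4,5-tris(benzyloxy)benzaldehyde | O=Cc1cc(OCc9ccccc9)c(OCc9ccccc9)c(OCc9ccccc9)c1Br | intermediate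
6 | 3,4,5-tris(benzyloxy)-2-[3,4,5-tris(benzyloxy)phenoxy]benzaldehyde | O=Cc1cc(OCc9ccccc9)c(OCc9ccccc9)c(OCc9ccccc9)c1Oc2cc(OCc9ccccc9)c(OCc9ccccc9)c(OCc9ccccc9)c2 | intermediate
7 | 3,4,5-tris(benzyloxy)-2-[3,4,5-tris(benzyloxy)phenoxy]phenyl formate | O=COc1cc(OCc9ccccc9)c(OCc9ccccc9)c(OCc9ccccc9)c1Oc2cc(OCc9ccccc9)c(OCc9ccccc9)c(OCc9ccccc9)c2 | intermediate
8 | 3,4,5-tris(benzyloxy)-2-[3,4,5-tris(benzyloxy)phenoxy]phenol | Oc1cc(OCc9ccccc9)c(OCc9ccccc9)c(OCc9ccccc9)c1Oc2cc(OCc9ccccc9)c(OCc9ccccc9)c(OCc9ccccc9)c2 | intermediate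
9 | 2-chloro-N-methoxy-N-methylacetamide | CON(C)C(=O)CCl | starting material
10 | N-methoxy-N-methyl-2-{3,4,5-tris(benzyloxy)-2-[3,4,5-tris(benzyloxy)phenoxy]phenoxy}acetamide | CON(C)C(=O)COc1cc(OCc9ccccc9)c(OCc9ccccc9)c(OCc9ccccc9)c1Oc2cc(OCc9ccccc9)c(OCc9ccccc9)c(OCc9ccccc9)c2 | intermediate
11 | 2,4,6-trihydroxybenzaldehyde | O=Cc1c(O)cc(O)cc1O | starting material
12 | 2,4,6-tris(benzyloxy)benzaldehyde | O=Cc1c(OCc9ccccc9)cc(OCc9ccccc9)cc1OCc9ccccc9 | intermediate
13 | 2,4,6-tris(benzyloxy)phenyl formate | O=COc1c(OCc9ccccc9)cc(OCc9ccccc9)cc1OCc9ccccc9 | intermediate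
14 | 2,4,6-tris(benzyloxy)phenol | Oc1c(OCc9ccccc9)cc(OCc9ccccc9)cc1OCc9ccccc9 | intermediate
15 | 1,3-bis(benzyloxy)-5-bromobenzene | Brc1cc(OCc9ccccc9)cc(OCc9ccccc9)c1 | starting material
16 | 2-bromo-4,6-bis(benzyloxy)benzaldehyde | O=Cc1c(Br)cc(OCc9ccccc9)cc1OCc9ccccc9 | intermediate
17 | 4,6-bis(benzyloxy)-2-[2,4,6-tris(benzyloxy)phenoxy]benzaldehyde | O=Cc1c(Oc2c(OCc9ccccc9)cc(OCc9ccccc9)cc2OCc9ccccc9)cc(OCc9ccccc9)cc1OCc9ccccc9 | intermediate
18 | 2,4-bis(benzyloxy)-6-[2,4,6-tris(benzyloxy)phenoxy]phenyl formate | O=COc1c(Oc2c(OCc9ccccc9)cc(OCc9ccccc9)cc2OCc9ccccc9)cc(OCc9ccccc9)cc1OCc9ccccc9 | intermediate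
19 | 2,4-bis(benzyloxy)-6-[2,4,6-tris(benzyloxy)phenoxy]phenol | Oc1c(Oc2c(OCc9ccccc9)cc(OCc9ccccc9)cc2OCc9ccccc9)cc(OCc9ccccc9)cc1OCc9ccccc9 | intermediate
20 | methyl but-2-ynoate | CC#CC(=O)OC | starting material
21 | methyl (E)-3-{2,4-bis(benzyloxy)-6-[2,4,6-tris(benzyloxy)phenoxy]phenoxy}but-2-enoate | COC(=O)/C=C(/Oc1c(Oc2c(OCc9ccccc9)cc(OCc9ccccc9)cc2OCc9ccccc9)cc(OCc9ccccc9)cc1OCc9ccccc9)C | intermediate
22 | methyl (E)-3-{2,4-bis(benzyloxy)-6-[2,4,6-tris(benzyloxy)phenoxy]phenoxy}-5-oxo-6-{3,4,5-tris(benzyloxy)-2-[3,4,5-tris(benzyloxy)phenoxy]phenoxy}hex-2-enoate | COC(=O)/C=C(/Oc1c(Oc2c(OCc9ccccc9)cc(OCc9ccccc9)cc2OCc9ccccc9)cc(OCc9ccccc9)cc1OCc9ccccc9)CC(=O)COc3cc(OCc9ccccc9)c(OCc9ccccc9)c(OCc9ccccc9)c3Oc4cc(OCc9ccccc9)c(OCc9ccccc9)c(OCc9ccccc9)c4 | intermediate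
23 | 5-{2,4-bis(benzyloxy)-6-[2,4,6-tris(benzyloxy)phenoxy]phenoxy}-2-{3,4,5-tris(benzyloxy)-2-[3,4,5-tris(benzyloxy)phenoxy]phenoxy}benzene-1,3-diol | Oc1cc(Oc2c(Oc3c(OCc9ccccc9)cc(OCc9ccccc9)cc3OCc9ccccc9)cc(OCc9ccccc9)cc2OCc9ccccc9)cc(O)c1Oc4cc(OCc9ccccc9)c(OCc9ccccc9)c(OCc9ccccc9)c4Oc5cc(OCc9ccccc9)c(OCc9ccccc9)c(OCc9ccccc9)c5 | intermediate
24 | 5-[2,4-dihydroxy-6-(2,4,6-trihydroxyphenoxy)phenoxy]-2-[3,4,5-trihydroxy-2-(3,4,5-trihydroxyphenoxy)phenoxy]benzene-1,3-diol | Oc1cc(O)c(Oc2cc(O)cc(O)c2Oc2cc(O)c(Oc3cc(O)c(O)c(O)c3Oc3cc(O)c(O)c(O)c3)c(O)c2)c(O)c1 | target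

**Step count**

Total: 15 steps. Longest linear sequence: 8 steps (steps 7, 8, 10, 11, 12, 13, 14, 15; the branch from 1 through steps 1, 2, 4, 5, 6, 13, 14, 15 is equally long).

**Steps most likely to fail**

1. Step 14. O-acylation by the enolate oxygen (lactonisation) may outpace C-acylation and stall there, or the ring A–B phenoxide may be lost from the carbon 4 anion by elimination or by exchange with alkoxide. The fallback replaces the direct closure by a two-stage ring transformation. Setting out from 22, DBU in toluene at 80 °C would drive the lactonisation on purpose to 4-{2,4-bis(benzyloxy)-6-[2,4,6-tris(benzyloxy)phenoxy]phenoxy}-6-({3,4,5-tris(benzyloxy)-2-[3,4,5-tris(benzyloxy)phenoxy]phenoxy}methyl)-2H-pyran-2-one F1. Heating F1 with Mg(OMe)2 in MeOH/THF would then open the lactone at its carbonyl and close the magnesium-chelated keto ester enolate by Claisen condensation, the pyranone-to-phloroglucinol ring transformation, coming back to the route at 23.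

2. Step 13. The lithium dienolate may fragment with loss of the ring A–B phenoxide, acylation may occur at the α-carbon, or the dienolate may be quenched by proton transfer from the α-aryloxy amide. The fallback uses no dienolate and adds the ring A–B phenol last; it sets out from 8 and 19.
   - Alkylation of 8 with epichlorohydrin (K2CO3, DMF) would give racemic 2-({3,4,5-tris(benzyloxy)-2-[3,4,5-tris(benzyloxy)phenoxy]phenoxy}methyl)oxirane F2.
   - Opening of the epoxide at its terminal carbon with lithiated methyl propiolate (n-BuLi, BF3·OEt2, THF, −78 °C) would give racemic methyl 5-hydroxy-6-{3,4,5-tris(benzyloxy)-2-[3,4,5-tris(benzyloxy)phenoxy]phenoxy}hex-2-ynoate F3.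
   - Silylation (TBSCl, imidazole) would give the tert-butyldimethylsilyl ether F4.
   - Oxa-Michael addition of 19 (Cs2CO3, DMF), the reaction type of step 12, would give the racemic (E)-3-aryloxy-5-silyloxy enoate F5.
   - Buffered HF·pyridine would release the racemic 5-hydroxy enoate F6, and Dess–Martin periodinane (NaHCO3, CH2Cl2) would oxidise it to the ketone, coming back to the route at 22.

3. Step 4. Substitution at a bromide flanked by a formyl and a benzyloxy group may be too slow, so that hydrodebromination or degradation of the aldehyde takes over. The fallback is the classical carboxylate-directed Ullmann ether synthesis of ortho-halobenzoic acids; it sets out from 5.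
   - Pinnick oxidation (NaClO2, NaH2PO4, 2-methylbut-2-ene, t-BuOH/H2O) would give 2-bromo-3,4,5-tris(benzyloxy)benzoic acid F7.
   - Condensation with 4 (Cu powder, CuI, K2CO3, pyridine/DMF, 120 °C) would give 3,4,5-tris(benzyloxy)-2-[3,4,5-tris(benzyloxy)phenoxy]benzoic acid F8.
   - LiAlH4 in THF would reduce it to {3,4,5-tris(benzyloxy)-2-[3,4,5-tris(benzyloxy)phenoxy]phenyl}methanol F9, and MnO2 in CH2Cl2 would oxidise this benzylic alcohol to the aldehyde, coming back to the route at 6.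

**Further compounds**

F1 | step 14 | 4-{2,4-bis(benzyloxy)-6-[2,4,6-tris(benzyloxy)phenoxy]phenoxy}-6-({3,4,5-tris(benzyloxy)-2-[3,4,5-tris(benzyloxy)phenoxy]phenoxy}methyl)-2H-pyran-2-one | O=C1C=C(Oc2c(Oc3c(OCc9ccccc9)cc(OCc9ccccc9)cc3OCc9ccccc9)cc(OCc9ccccc9)cc2OCc9ccccc9)C=C(COc4cc(OCc9ccccc9)c(OCc9ccccc9)c(OCc9ccccc9)c4Oc5cc(OCc9ccccc9)c(OCc9ccccc9)c(OCc9ccccc9)c5)O1
F2 | step 13 | 2-({3,4,5-tris(benzyloxy)-2-[3,4,5-tris(benzyloxy)phenoxy]phenoxy}methyl)oxirane (racemic) | C1OC1COc1cc(OCc9ccccc9)c(OCc9ccccc9)c(OCc9ccccc9)c1Oc2cc(OCc9ccccc9)c(OCc9ccccc9)c(OCc9ccccc9)c2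
F3 | step 13 | methyl 5-hydroxy-6-{3,4,5-tris(benzyloxy)-2-[3,4,5-tris(benzyloxy)phenoxy]phenoxy}hex-2-ynoate (racemic) | COC(=O)C#CCC(O)COc1cc(OCc9ccccc9)c(OCc9ccccc9)c(OCc9ccccc9)c1Oc2cc(OCc9ccccc9)c(OCc9ccccc9)c(OCc9ccccc9)c2
F4 | step 13 | methyl 5-[(tert-butyldimethylsilyl)oxy]-6-{3,4,5-tris(benzyloxy)-2-[3,4,5-tris(benzyloxy)phenoxy]phenoxy}hex-2-ynoate (racemic) | COC(=O)C#CCC(O[Si](C)(C)C(C)(C)C)COc1cc(OCc9ccccc9)c(OCc9ccccc9)c(OCc9ccccc9)c1Oc2cc(OCc9ccccc9)c(OCc9ccccc9)c(OCc9ccccc9)c2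
F5 | step 13 | methyl (E)-3-{2,4-bis(benzyloxy)-6-[2,4,6-tris(benzyloxy)phenoxy]phenoxy}-5-[(tert-butyldimethylsilyl)oxy]-6-{3,4,5-tris(benzyloxy)-2-[3,4,5-tris(benzyloxy)phenoxy]phenoxy}hex-2-enoate (racemic) | COC(=O)/C=C(/Oc1c(Oc2c(OCc9ccccc9)cc(OCc9ccccc9)cc2OCc9ccccc9)cc(OCc9ccccc9)cc1OCc9ccccc9)CC(O[Si](C)(C)C(C)(C)C)COc3cc(OCc9ccccc9)c(OCc9ccccc9)c(OCc9ccccc9)c3Oc4cc(OCc9ccccc9)c(OCc9ccccc9)c(OCc9ccccc9)c4
F6 | step 13 | methyl (E)-3-{2,4-bis(benzyloxy)-6-[2,4,6-tris(benzyloxy)phenoxy]phenoxy}-5-hydroxy-6-{3,4,5-tris(benzyloxy)-2-[3,4,5-tris(benzyloxy)phenoxy]phenoxy}hex-2-enoate (racemic) | COC(=O)/C=C(/Oc1c(Oc2c(OCc9ccccc9)cc(OCc9ccccc9)cc2OCc9ccccc9)cc(OCc9ccccc9)cc1OCc9ccccc9)CC(O)COc3cc(OCc9ccccc9)c(OCc9ccccc9)c(OCc9ccccc9)c3Oc4cc(OCc9ccccc9)c(OCc9ccccc9)c(OCc9ccccc9)c4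
F7 | step 4 | 2-bromo-3,4,5-tris(benzyloxy)benzoic acid | OC(=O)c1cc(OCc9ccccc9)c(OCc9ccccc9)c(OCc9ccccc9)c1Br
F8 | step 4 | 3,4,5-tris(benzyloxy)-2-[3,4,5-tris(benzyloxy)phenoxy]benzoic acid | OC(=O)c1cc(OCc9ccccc9)c(OCc9ccccc9)c(OCc9ccccc9)c1Oc2cc(OCc9ccccc9)c(OCc9ccccc9)c(OCc9ccccc9)c2
F9 | step 4 | {3,4,5-tris(benzyloxy)-2-[3,4,5-tris(benzyloxy)phenoxy]phenyl}methanol | OCc1cc(OCc9ccccc9)c(OCc9ccccc9)c(OCc9ccccc9)c1Oc2cc(OCc9ccccc9)c(OCc9ccccc9)c(OCc9ccccc9)c2
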